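At late times I cared about two things in this flask: how much had reacted, and how that was shared between the two mirror-image substrates.

- south-west: left-handed substrate 1 M; right-handed substrate 1 M; coupling partner 0.60 M; precatalyst 200 mM; the very flask that is asked about, followed so far
- flask: left-handed substrate 1.0 M; coupling partner 0.600 M; precatalyst 200 mM; right-handed substrate 1.0 M; time 15 h

The recipe sets 0.600 M of coupling partner against 2.00 M of substrates together, and each substrate turn takes one coupling partner, so I expected it to be the limiting reagent.

- south-west (time / min: left-handed substrate / %, right-handed substrate / %): 12.0: 50.3, 49.6; 25.0: 49.1, 50.0; 40.0: 47.3, 48.8; 50.0: 47.2, 48.9; 60.0: 44.4, 48.5; 80.0: 43.7, 47.6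

(standard deviation of a reading: 0.5 percentage points)

- free catalyst is single-handed; left-handed substrate and right-handed substrate are mirror images of each other, charged as a racemate, each of them at the stated concentration
- what was read earlier has a scatter of 0.5 percentage points, one standard deviation
- steps thought possible: free catalyst -> spent catalyst; coupling partner + free catalyst + left-handed substrate -> free catalyst + left-handed product; 2 coupling partner -> self-condensation product; coupling partner + precatalyst -> free catalyst + spent reagent; coupling partner + free catalyst + right-handed substrate -> free catalyst + right-handed product
- an excess is the difference of the two amounts in percent of their sum
- an excess is below zero if the other one leads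

But the readings stop at 80.0 min, earlier than the asked 15 h, so I wanted a quantity that carries over. Both substrate steps use the same free catalyst and coupling partner, so these cancel when the two losses are compared, however they change in time. So I worked with the fraction left and not the fraction made. At 80.0 min the left-handed substrate stood at 87.4 % of its own charge and the right-handed at 95.2 %, which gave 2.74 for the selectivity factor, the logarithm of the first fraction left divided by that of the second. This is a rough reading, since the right-handed loss of 2.4 percentage points carries a scatter of 0.5 points. It put the excess in the first product at 46.5 %, so I expected a lower excess later, as the left-handed substrate thinned.

- part of the left-handed substrate and right-handed substrate charged together that has reacted at 15 h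
- excess of left-handed product over right-handed product in the product at 15 h
- excess of right-handed substrate over left-handed substrate among what is left of the two at 15 h

The forecast read the factor as 2.8, “with a fairly wide error”, and gave 16 % reacted, an excess of 44 % in the product and an excess of 8.3 % in the substrate left.

    free catalyst → spent catalyst (k = 0.0382 h⁻¹)
    coupling partner + free catalyst + left-handed substrate → free catalyst + left-handed product (k = 5.86 L² mol⁻² h⁻¹)
    2 coupling partner → self-condensation product (k = 0.142 L mol⁻¹ h⁻¹)
    coupling partner + precatalyst → free catalyst + spent reagent (k = 0.868 L mol⁻¹ h⁻¹)
    coupling partner + free catalyst + right-handed substrate → free catalyst + right-handed product (k = 2.12 L² mol⁻² h⁻¹)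

This flask gave 20.0 % reacted, an excess of 42.7 % in the product and an excess of 10.7 % in the substrate left. It stopped because its coupling partner was used up: 0.012 % of that charge stood at 15.0 h, less than the 89 % of right-handed substrate, and the same run without that using up had 96.3 % reacted. Its right-handed fraction left, 89 %, raised to 2.74, gives 71.7 % for the left-handed one, and this flask kept 71 %. A neighbouring flask, the same but with 2.4 M of coupling partner, kept 47.6 % of its right-handed substrate; raised to 2.74, that fraction puts the left-handed substrate at 6.56 % of the two charged, and that flask held 6.44 %.

Readings and results are calculated on assumed constants, noise included.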